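**Plan**
- Retrosynthesis: first cut the aryl ether bond O1–C8a of ring C, giving an acyclic (S)-aldol whose ring A carries fluorine at C8a. Then cut C2–C3 (aldol) into a ring A methyl ketone enol silane and a ring B aldehyde. Finally cut the aryl–alkyne and aryl–prenyl bonds of ring B back to 3-bromo-5-iodo-4-methoxybenzaldehyde.
- Forward: ring B aldehyde is built first (iodination, methylation, Sonogashira, Stille, semi-hydrogenation, silylation). The ring A ketone is made from 5-fluororesorcinol. The two are joined by aldol, ring C is closed last, and one fluoride step removes all silyl groups.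
- Enabling feature: C8a of ring A is ortho to the C4 ketone, so C4=O/C4a=C8a–F is a vinylogous acyl fluoride. The C2 oxygen sits five atoms away (six-membered transition state), and both ring A oxygens are meta to C8a.
- Stereochemistry: C2 (S) comes from a catalytic enantioselective Mukaiyama aldol (Si-face addition) and is not touched by the ring closure. The (Z)-alkene comes from syn semi-hydrogenation of the alkyne.

Key step: step 11

Remark: the target is read as (2S). The (S,S)-bisphosphoramide is chosen on the premise that its (R,R)-antipode delivers enol silanes to the Re face of aryl aldehydes; this is recalled, not certain, so the configuration of the aldol should be confirmed by Mosher ester analysis, and the antipodal catalyst used if needed.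

**Step 1**
Reactants: 1 3-bromo-4-hydroxybenzaldehyde
Product: 2 3-bromo-4-hydroxy-5-iodobenzaldehyde
Conditions: NIS, AcOH, rt
Reagents that add atoms: N-iodosuccinimide, O=C1CCC(=O)N1I
Why: Electrophilic aromatic iodination should occur at the only free position ortho to the phenol, which is also meta to the aldehyde.

**Step 2**
Reactants: 2 3-bromo-4-hydroxy-5-iodobenzaldehyde
Product: 3 3-bromo-5-iodo-4-methoxybenzaldehyde
Conditions: MeI, K2CO3, DMF, rt
Reagents that add atoms: iodomethane, CI
Why: Williamson O-methylation of the acidic 2,6-dihalophenol should proceed cleanly under carbonate conditions and fixes the 4'-methoxy group of ring B.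

**Step 3**
Reactants: 3 3-bromo-5-iodo-4-methoxybenzaldehyde; 4 2-methylbut-3-yn-2-ol
Product: 5 3-bromo-5-(3-hydroxy-3-methylbut-1-yn-1-yl)-4-methoxybenzaldehyde
Conditions: PdCl2(PPh3)2 (2 mol %), CuI (4 mol %), Et3N, THF, rt
Reagents that add atoms: none
Why: Sonogashira coupling should be selective for C–I over C–Br at room temperature because oxidative addition of zerovalent palladium into the aryl iodide is much faster, and the aldehyde and free tertiary alcohol are tolerated.

**Step 4**
Reactants: 5 3-bromo-5-(3-hydroxy-3-methylbut-1-yn-1-yl)-4-methoxybenzaldehyde; 6 tributyl(3-methylbut-2-en-1-yl)stannane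
Product: 7 3-(3-hydroxy-3-methylbut-1-yn-1-yl)-4-methoxy-5-(3-methylbut-2-en-1-yl)benzaldehyde
Conditions: Pd(PPh3)4 (5 mol %), DMF, 95 °C
Reagents that add atoms: none
Why: Stille coupling of the remaining aryl bromide with the prenylstannane should give the linear prenyl arene, since reductive elimination from the allylpalladium intermediate occurs at the unsubstituted allyl terminus.

**Step 5**
Reactants: 7 3-(3-hydroxy-3-methylbut-1-yn-1-yl)-4-methoxy-5-(3-methylbut-2-en-1-yl)benzaldehyde
Product: 8 3-[(1Z)-3-hydroxy-3-methylbut-1-en-1-yl]-4-methoxy-5-(3-methylbut-2-en-1-yl)benzaldehyde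
Conditions: H2 (1 atm), Pd/CaCO3 poisoned with Pb(OAc)2 (Lindlar catalyst), quinoline, EtOAc, rt
Reagents that add atoms: none
Why: Lindlar semi-hydrogenation delivers hydrogen syn on the poisoned palladium surface and should give the (Z)-alkene while leaving the trisubstituted prenyl alkene and the aldehyde untouched.

**Step 6**
Reactants: 8 3-[(1Z)-3-hydroxy-3-methylbut-1-en-1-yl]-4-methoxy-5-(3-methylbut-2-en-1-yl)benzaldehyde
Product: 9 4-methoxy-3-(3-methylbut-2-en-1-yl)-5-[(1Z)-3-methyl-3-(triethylsilyloxy)but-1-en-1-yl]benzaldehyde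
Conditions: TESOTf, 2,6-lutidine, CH2Cl2, −78 to 0 °C
Reagents that add atoms: triethylsilyl trifluoromethanesulfonate, CC[Si](CC)(CC)OS(=O)(=O)C(F)(F)F
Why: Silyl triflate silylation of the tertiary alcohol under lutidine buffering masks the only protic group before the Lewis-acidic aldol and the base-mediated ring closure.

**Step 7**
Reactants: 10 5-fluorobenzene-1,3-diol
Product: 11 1-(2-fluoro-4,6-dihydroxyphenyl)ethan-1-one
Conditions: AcOH, ZnCl2, 140 °C
Reagents that add atoms: acetic acid, CC(=O)O
Why: Nencki-type Friedel–Crafts C-acylation should occur para to one hydroxyl and ortho to the other (next to fluorine), as with other 5-substituted resorcinols, and not at the hindered carbon between the two hydroxyls.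

**Step 8**
Reactants: 11 1-(2-fluoro-4,6-dihydroxyphenyl)ethan-1-one
Product: 12 1-[2-fluoro-4,6-bis(triisopropylsilyloxy)phenyl]ethan-1-one
Conditions: TIPSOTf (2.3 equiv), 2,6-lutidine, CH2Cl2, 0 °C to rt
Reagents that add atoms: triisopropylsilyl trifluoromethanesulfonate, CC(C)[Si](OS(=O)(=O)C(F)(F)F)(C(C)C)C(C)C
Why: Silyl triflate silylation protects both phenols, including the chelated ortho one, as bulky TIPS ethers that should survive the amide base of step 11 and leave with fluoride at the end.

**Step 9**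
Reactants: 12 1-[2-fluoro-4,6-bis(triisopropylsilyloxy)phenyl]ethan-1-one
Product: 13 {1-[2-fluoro-4,6-bis(triisopropylsilyloxy)phenyl]ethenyl}oxy(trimethyl)silane
Conditions: TMSOTf, Et3N, CH2Cl2, 0 °C
Reagents that add atoms: trimethylsilyl trifluoromethanesulfonate, C[Si](C)(C)OS(=O)(=O)C(F)(F)F
Why: Soft enolisation of the methyl ketone with TMSOTf and Et3N should give the terminal enol silane needed for the Mukaiyama aldol.

**Step 10**
Reactants: 9 4-methoxy-3-(3-methylbut-2-en-1-yl)-5-[(1Z)-3-methyl-3-(triethylsilyloxy)but-1-en-1-yl]benzaldehyde; 13 {1-[2-fluoro-4,6-bis(triisopropylsilyloxy)phenyl]ethenyl}oxy(trimethyl)silane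
Product: 15 (3S)-1-[2-fluoro-4,6-bis(triisopropylsilyloxy)phenyl]-3-hydroxy-3-{4-methoxy-3-(3-methylbut-2-en-1-yl)-5-[(1Z)-3-methyl-3-(triethylsilyloxy)but-1-en-1-yl]phenyl}propan-1-one, via trichlorosilyl aldolate 14 (not isolated)
Conditions: SiCl4 (1.2 equiv), (S,S)-bisphosphoramide (pentane-1,5-diyl-linked, from two (S)-N,N'-dimethyl-1,1'-binaphthyl-2,2'-diamine units; 5 mol %), i-Pr2NEt (10 mol %), CH2Cl2, −78 °C; then sat. aq. NaHCO3
Reagents that add atoms: silicon tetrachloride, Cl[Si](Cl)(Cl)Cl (its SiCl3 group is carried only by 14)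
Why: Catalytic enantioselective Mukaiyama aldol addition under Lewis-base activation of SiCl4, in which the chiral phosphoramide-bound trichlorosilyl cation binds aldehyde 9 and the enol silane should add through an open transition state to the Si face of the formyl group, setting the future C2 as (S).

**Step 11**
Reactants: 15 (3S)-1-[2-fluoro-4,6-bis(triisopropylsilyloxy)phenyl]-3-hydroxy-3-{4-methoxy-3-(3-methylbut-2-en-1-yl)-5-[(1Z)-3-methyl-3-(triethylsilyloxy)but-1-en-1-yl]phenyl}propan-1-one
Product: 17 (2S)-2-{4-methoxy-3-(3-methylbut-2-en-1-yl)-5-[(1Z)-3-methyl-3-(triethylsilyloxy)but-1-en-1-yl]phenyl}-5,7-bis(triisopropylsilyloxy)-2,3-dihydro-4H-chromen-4-one, via sodium alkoxide 16 (not isolated)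
Conditions: NaN(SiMe3)2 (1.05 equiv), THF, −78 to 0 °C; then pH 7 phosphate buffer
Reagents that add atoms: sodium bis(trimethylsilyl)amide, C[Si](C)(C)[N-][Si](C)(C)C.[Na+] (its sodium is carried only by 16)
Why: Deprotonation of the C2 hydroxyl at −78 °C gives sodium alkoxide 16, whose oxygen adds to the fluorine-bearing ring A carbon ortho to the ketone to form a Meisenheimer adduct stabilised as the enolate of the C4 carbonyl, and loss of fluoride restores the arene (addition–elimination, SNAr). The closest known reaction type is the intramolecular SNAr O-arylation of alcohols and phenols by ortho-fluoroaryl ketones used to make chroman-4-ones, chromones and xanthones. Ring C closes in the 6-endo-trig mode with respect to the C4a=C8a bond that relays the charge to the ketone, through a six-membered transition state. No stereocentre is formed: C2 was set in step 10 and its C–O bond is never broken, so the configuration is carried over unchanged, which the reversible oxa-Michael closure of a chalcone cannot guarantee. The step needs chemoselectivity for O-arylation over retro-aldol cleavage, E1cB dehydration and silyl transfer, and site selectivity for C–F over C–OSi; these should be secured by quantitative kinetic O-deprotonation with one equivalent of a non-nucleophilic amide base at low temperature, by fluoride being the only good nucleofuge ortho to the carbonyl, by both silyloxy groups being meta to the reacting carbon so that they do not oppose the Meisenheimer charge, and by the bulk of the TIPS groups. Using no excess base should also keep the product from enolising at C3 and opening to the chalcone.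

**Step 12**
Reactants: 17 (2S)-2-{4-methoxy-3-(3-methylbut-2-en-1-yl)-5-[(1Z)-3-methyl-3-(triethylsilyloxy)but-1-en-1-yl]phenyl}-5,7-bis(triisopropylsilyloxy)-2,3-dihydro-4H-chromen-4-one
Product: 18 (2S)-5,7-dihydroxy-2-{3-[(1Z)-3-hydroxy-3-methylbut-1-en-1-yl]-4-methoxy-5-(3-methylbut-2-en-1-yl)phenyl}-2,3-dihydro-4H-chromen-4-one (CNP0223123.2)
Conditions: Bu4NF, AcOH (1:1, excess), THF, 0 °C to rt
Reagents that add atoms: none
Why: Fluoride-mediated desilylation buffered with acetic acid should cleave the two aryl TIPS ethers and the tertiary TES ether without base strong enough to open ring C or acid strong enough to ionise the tertiary allylic alcohol.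

**Compound list**
1 | 3-bromo-4-hydroxybenzaldehyde | O=Cc1ccc(O)c(Br)c1 | starting material
2 | 3-bromo-4-hydroxy-5-iodobenzaldehyde | O=Cc1cc(Br)c(O)c(I)c1 | intermediate
3 | 3-bromo-5-iodo-4-methoxybenzaldehyde | COc1c(Br)cc(C=O)cc1I | intermediate
4 | 2-methylbut-3-yn-2-ol | CC(C)(O)C#C | starting material
5 | 3-bromo-5-(3-hydroxy-3-methylbut-1-yn-1-yl)-4-methoxybenzaldehyde | COc1c(Br)cc(C=O)cc1C#CC(C)(C)O | intermediate
6 | tributyl(3-methylbut-2-en-1-yl)stannane | CCCC[Sn](CCCC)(CCCC)CC=C(C)C | starting material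
7 | 3-(3-hydroxy-3-methylbut-1-yn-1-yl)-4-methoxy-5-(3-methylbut-2-en-1-yl)benzaldehyde | COc1c(CC=C(C)C)cc(C=O)cc1C#CC(C)(C)O | intermediate
8 | 3-[(1Z)-3-hydroxy-3-methylbut-1-en-1-yl]-4-methoxy-5-(3-methylbut-2-en-1-yl)benzaldehyde | COc1c(/C=C\C(C)(C)O)cc(C=O)cc1CC=C(C)C | intermediate
9 | 4-methoxy-3-(3-methylbut-2-en-1-yl)-5-[(1Z)-3-methyl-3-(triethylsilyloxy)but-1-en-1-yl]benzaldehyde | COc1c(/C=C\C(C)(C)O[Si](CC)(CC)CC)cc(C=O)cc1CC=C(C)C | intermediate
10 | 5-fluorobenzene-1,3-diol | Oc1cc(O)cc(F)c1 | starting material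
11 | 1-(2-fluoro-4,6-dihydroxyphenyl)ethan-1-one | CC(=O)c1c(O)cc(O)cc1F | intermediate
12 | 1-[2-fluoro-4,6-bis(triisopropylsilyloxy)phenyl]ethan-1-one | CC(=O)c1c(F)cc(O[Si](C(C)C)(C(C)C)C(C)C)cc1O[Si](C(C)C)(C(C)C)C(C)C | intermediate
13 | {1-[2-fluoro-4,6-bis(triisopropylsilyloxy)phenyl]ethenyl}oxy(trimethyl)silane | C=C(O[Si](C)(C)C)c1c(F)cc(O[Si](C(C)C)(C(C)C)C(C)C)cc1O[Si](C(C)C)(C(C)C)C(C)C | intermediate
14 | O-trichlorosilyl ether of aldol 15 (trichlorosilyl aldolate, not isolated) | COc1c(/C=C\C(C)(C)O[Si](CC)(CC)CC)cc([C@@H](O[Si](Cl)(Cl)Cl)CC(=O)c2c(F)cc(O[Si](C(C)C)(C(C)C)C(C)C)cc2O[Si](C(C)C)(C(C)C)C(C)C)cc1CC=C(C)C | intermediate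
15 | (3S)-1-[2-fluoro-4,6-bis(triisopropylsilyloxy)phenyl]-3-hydroxy-3-{4-methoxy-3-(3-methylbut-2-en-1-yl)-5-[(1Z)-3-methyl-3-(triethylsilyloxy)but-1-en-1-yl]phenyl}propan-1-one | COc1c(/C=C\C(C)(C)O[Si](CC)(CC)CC)cc([C@@H](O)CC(=O)c2c(F)cc(O[Si](C(C)C)(C(C)C)C(C)C)cc2O[Si](C(C)C)(C(C)C)C(C)C)cc1CC=C(C)C | intermediate
16 | sodium alkoxide of aldol 15 (not isolated) | COc1c(/C=C\C(C)(C)O[Si](CC)(CC)CC)cc([C@@H]([O-])CC(=O)c2c(F)cc(O[Si](C(C)C)(C(C)C)C(C)C)cc2O[Si](C(C)C)(C(C)C)C(C)C)cc1CC=C(C)C.[Na+] | intermediate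
17 | (2S)-2-{4-methoxy-3-(3-methylbut-2-en-1-yl)-5-[(1Z)-3-methyl-3-(triethylsilyloxy)but-1-en-1-yl]phenyl}-5,7-bis(triisopropylsilyloxy)-2,3-dihydro-4H-chromen-4-one | COc1c(/C=C\C(C)(C)O[Si](CC)(CC)CC)cc([C@@H]2CC(=O)c3c(O[Si](C(C)C)(C(C)C)C(C)C)cc(O[Si](C(C)C)(C(C)C)C(C)C)cc3O2)cc1CC=C(C)C | intermediate
18 | (2S)-5,7-dihydroxy-2-{3-[(1Z)-3-hydroxy-3-methylbut-1-en-1-yl]-4-methoxy-5-(3-methylbut-2-en-1-yl)phenyl}-2,3-dihydro-4H-chromen-4-one | COc1c(/C=C\C(C)(C)O)cc([C@@H]2CC(=O)c3c(O)cc(O)cc3O2)cc1CC=C(C)C | target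

**Step count**
Total: 12 steps. Longest linear sequence: 9 steps (steps 1–6, then 10, 11, 12); the ring A branch (steps 7–9) joins at step 10.

**Steps most likely to fail**

1. Step 11. The alkoxide may revert by retro-aldol cleavage and recombine, which would erode the enantiopurity. It may also dehydrate by E1cB, or take the silyl group from the neighbouring aryl silyl ether, before it displaces fluoride.
 Fallback: the same bond is closed by palladium-catalysed C–O coupling on the bromo analogue; the route is left at aldehyde 9 and rejoined at 17. Commercial 5-bromobenzene-1,3-diol is taken through the operations of steps 7–9 to give 1-(2-bromo-4,6-dihydroxyphenyl)ethan-1-one F1, then 1-[2-bromo-4,6-bis(triisopropylsilyloxy)phenyl]ethan-1-one F2, then the enol silane {1-[2-bromo-4,6-bis(triisopropylsilyloxy)phenyl]ethenyl}oxy(trimethyl)silane F3. The aldol of step 10 between F3 and 9 should give, through the trichlorosilyl aldolate of the bromo series F4 (not isolated), the (3S)-bromo aldol F5. Ring C is then closed with Pd(OAc)2, 2-(di-tert-butylphosphino)-1,1'-binaphthyl and Cs2CO3 in toluene at 60 °C. The alkoxide then exists only on divalent palladium and the aryl ether forms by reductive elimination, so no free aldolate accumulates, and 17 should result.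

2. Step 10. The di-ortho-substituted enol silane may add slowly or with poor facial selectivity, or the sense of induction may be opposite to the one assumed.
 Fallback: the enantioselective catalysis is replaced by a kinetic aldol followed by resolution, from ketone 12 and aldehyde 9 back to 15. Ketone 12 is deprotonated with LiN(SiMe3)2 in THF at −78 °C to the lithium enolate of 12 F6 (not isolated). Aldehyde 9 is added and the mixture quenched with AcOH at −78 °C, so that the aldolate cannot cyclise, to give the racemic aldol F7. The enantiomers are separated by preparative chromatography on a chiral stationary phase (amylose tris(3,5-dimethylphenylcarbamate), supercritical CO2/MeOH), and the (S)-enantiomer, assigned by Mosher esters, is 15.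

3. Step 4. The prenyl group may transfer through its substituted terminus to give the 1,1-dimethylallyl isomer, and oxidative addition into the electron-rich, ortho-substituted aryl bromide may be slow.
 Fallback: the polarity of the coupling is reversed, from 5 back to 7. The aldehyde of 5 is masked with HC(OMe)3 and catalytic TsOH in MeOH as the dimethyl acetal of 5 F8. n-BuLi (2.1 equiv) in THF at −78 °C deprotonates the alcohol and exchanges bromine for lithium to give the O,C-dilithio species F9 (not isolated). CuBr·SMe2 followed by 1-bromo-3-methylbut-2-ene alkylates the aryl copper at the primary carbon to give the prenylated dimethyl acetal F10. Hydrolysis with 1 M HCl in THF returns aldehyde 7.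

**Further compounds**
F1 | step 11 | 1-(2-bromo-4,6-dihydroxyphenyl)ethan-1-one | CC(=O)c1c(O)cc(O)cc1Br
F2 | step 11 | 1-[2-bromo-4,6-bis(triisopropylsilyloxy)phenyl]ethan-1-one | CC(=O)c1c(Br)cc(O[Si](C(C)C)(C(C)C)C(C)C)cc1O[Si](C(C)C)(C(C)C)C(C)C
F3 | step 11 | {1-[2-bromo-4,6-bis(triisopropylsilyloxy)phenyl]ethenyl}oxy(trimethyl)silane | C=C(O[Si](C)(C)C)c1c(Br)cc(O[Si](C(C)C)(C(C)C)C(C)C)cc1O[Si](C(C)C)(C(C)C)C(C)C
F4 | step 11 | trichlorosilyl aldolate of the bromo series (not isolated) | COc1c(/C=C\C(C)(C)O[Si](CC)(CC)CC)cc([C@@H](O[Si](Cl)(Cl)Cl)CC(=O)c2c(Br)cc(O[Si](C(C)C)(C(C)C)C(C)C)cc2O[Si](C(C)C)(C(C)C)C(C)C)cc1CC=C(C)C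
F5 | step 11 | (3S)-1-[2-bromo-4,6-bis(triisopropylsilyloxy)phenyl]-3-hydroxy-3-{4-methoxy-3-(3-methylbut-2-en-1-yl)-5-[(1Z)-3-methyl-3-(triethylsilyloxy)but-1-en-1-yl]phenyl}propan-1-one | COc1c(/C=C\C(C)(C)O[Si](CC)(CC)CC)cc([C@@H](O)CC(=O)c2c(Br)cc(O[Si](C(C)C)(C(C)C)C(C)C)cc2O[Si](C(C)C)(C(C)C)C(C)C)cc1CC=C(C)C
F6 | step 10 | lithium enolate of ketone 12 (not isolated) | [Li+].C=C([O-])c1c(F)cc(O[Si](C(C)C)(C(C)C)C(C)C)cc1O[Si](C(C)C)(C(C)C)C(C)C
F7 | step 10 | racemic 1-[2-fluoro-4,6-bis(triisopropylsilyloxy)phenyl]-3-hydroxy-3-{4-methoxy-3-(3-methylbut-2-en-1-yl)-5-[(1Z)-3-methyl-3-(triethylsilyloxy)but-1-en-1-yl]phenyl}propan-1-one | COc1c(/C=C\C(C)(C)O[Si](CC)(CC)CC)cc(C(O)CC(=O)c2c(F)cc(O[Si](C(C)C)(C(C)C)C(C)C)cc2O[Si](C(C)C)(C(C)C)C(C)C)cc1CC=C(C)C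
F8 | step 4 | 4-[3-bromo-5-(dimethoxymethyl)-2-methoxyphenyl]-2-methylbut-3-yn-2-ol | COc1c(Br)cc(C(OC)OC)cc1C#CC(C)(C)O
F9 | step 4 | O,C-dilithio species from F8 (not isolated) | COc1c([Li])cc(C(OC)OC)cc1C#CC(C)(C)O[Li]
F10 | step 4 | 4-[5-(dimethoxymethyl)-2-methoxy-3-(3-methylbut-2-en-1-yl)phenyl]-2-methylbut-3-yn-2-ol | COc1c(CC=C(C)C)cc(C(OC)OC)cc1C#CC(C)(C)O
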